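**Structural features**

The target is an isoflavone: a 4H-chromen-4-one, in which benzo ring A is fused to the 4-pyranone ring C through C4a–C8a, carrying aryl ring B on C3 through the C3–C1' bond. Ring A has one oxygen substituent, at C7, etherified with a 3-methylbut-2-enyl (prenyl) group. Ring B carries a free hydroxyl at C3' next to a methoxyl at C4'. There is no stereocentre and no double bond whose configuration must be set, so the problem is purely one of regiochemistry and chemoselectivity. The fragile parts are the allylic aryl ether (ionised by strong protic or Lewis acids, prone to Claisen rearrangement on strong heating, lost on hydrogenation), the electrophilic C2 of the pyranone (ring opening by hard nucleophiles) and the free phenol. The real difficulty is to tell the two phenolic oxygens apart so that O7 alone is prenylated and, when ring A is built and not bought, to place its oxygen on C7 and not on C6. The key step uses the fact that C4a=C8a of the chromone is the C5=C6 bond of a monocyclic 3-aryl-4-pyranone. With a phenylsulfinyl group on C5 this bond becomes a doubly activated dienophile, carbons C5–C8 come from a 1-methoxy-3-silyloxybutadiene whose silyloxy carbon becomes C7, and the sulfinyl and methoxy groups leave to supply the two unsaturations that make ring A aromatic.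

**Logic of the disconnections**

15 ⇒ 14. The O3'–Si bond is cut. The last operation should be an unmasking that the prenyl ether tolerates, and fluoride is such a reagent. The gain is that the ring B phenol stays inert through the whole sequence. The demand is that the silyl ether survives hot amide acetal, aqueous acid, a thermal cycloaddition and carbonate, which is why a triisopropylsilyl group is used.

14 ⇒ 12 + 13. The O7–CH2 bond of the prenyl ether is cut. The acid- and heat-sensitive allylic ether is thereby introduced only after the thermal and acidic benzannulation. Because 12 has one free hydroxyl, the alkylation needs no site selectivity. The forward step must give O-alkylation at the primary carbon of 13 and must not move the silyl group.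

12 ⇒ 8 + 9. The bonds C8–C8a and C4a–C5 are cut, after formally adding back benzenesulfenic acid, methanol and the silyl group. This removes ring A completely and reduces the bicycle to a monocyclic pyranone plus a commercial four-carbon diene. The forward step must engage only the sulfinyl-bearing double bond of 8, must orient 9 so that its oxygen ends at C7, and must aromatise without harming the aryl silyl ether.

8 ⇒ 6 (through 7). The bonds O1–C2 and O1–C6 and the bonds C2–C3 and C5–C6 are cut, which takes out the ring oxygen and the two one-carbon units. Ketone 6 has an acidic methylene on each side of the carbonyl, and each can take up one formyl-equivalent carbon from an amide acetal. The heterocycle is reduced to an open-chain ketone. The forward step must drive both condensations to completion and close the ring with acid mild enough for the sulfoxide and the silyl ether.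

6 ⇒ 3 + 4 (through 5). The bond between the carbonyl carbon and the sulfur-bearing methylene is cut. This is a Claisen-type acylation and divides 6 into an arylacetate and a one-carbon sulfinyl unit, both simple. The demand is that carbonyl addition of 5 outruns proton abstraction from the benzylic methylene of 3, and that a second equivalent of base is present because 6 is more acidic than 4.

3 ⇒ 2 ⇒ 1. The O–Si bond and the ester O–CH3 bond are cut. The acid must be an ester to serve as acylating agent and the phenol must be masked before any strong base is used. Both forward steps are routine.

**Other disconnections considered**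

Alternative 1: The cut is C4–C4a, made when the aryl ether bond O1–C8a is already in place. In the forward direction the acrylic acid A1, whose carboxyl and aryloxy groups stand cis on the double bond, is activated by (CF3CO)2O as a mixed anhydride and acylates the resorcinol-derived ring intramolecularly (six-membered Friedel–Crafts closure) to give the dibenzyl ether A2.
- In favour: ring A is bought as a cheap resorcinol monoether and not built. The closure is a metal-free electrophilic substitution on a strongly activated arene. It rests on firmer precedent than the cycloaddition of the chosen plan, and on that point this alternative is the better one.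
- Against: acylation can occur para to the benzyloxy group (leading to A2) or between the two oxygens (leading to the 5-oxygenated isomer), so the C7 pattern rests on a steric preference. Only the cis-configured acid can close, the acid-labile enol ether must survive the anhydride, and the electron-rich ring B may be trifluoroacetylated.
- Endgame: both oxygens of A2 carry benzyl groups. Hydrogenolysis has to come before prenylation, since it would otherwise saturate the prenyl alkene, and it frees both phenols at once. The final alkylation must then distinguish O7 from O3' by acidity alone, whereas 12 has a single free hydroxyl.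
- Comparison: both plans close one ring in the key step. A1 needs about four steps and three more follow A2, so the two plans are about equal in length. The alternative is better on cost of materials and scalability; the chosen plan is better on control of the two regiochemical questions.

Alternative 2: The cuts are O1–C8a and C4–C4a, made in one operation that closes no ring. CsF releases an aryne from the silyl triflate A3. The carboxylate of acid A4 adds to the aryne carbon remote from chlorine, the aryl anion next to chlorine attacks the acyl carbon, and the four-membered intermediate opens to the ortho-hydroxyaryl ketone A5 (formal insertion into the acyl C–O bond). Acid would later unmask the acetal and close ring C.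
- In favour: rings A and B are joined convergently under mild fluoride conditions. Two bonds form in one step, which equals the chosen key step in bond count and betters it in convergence. The later ring closure is trivial.
- Against: the chlorine serves only to steer the addition to the aryne and must be removed again. The tetrasubstituted arene A3 costs several steps. Protonation of the aryl anion, which gives a simple aryl ester, competes with acyl transfer.
- Endgame: fluoride excludes silyl protection, so benzyl ethers are used, and the diphenol discrimination of Alternative 1 returns after hydrogenolysis. The stereocentre of A5 is irrelevant because it becomes the sp2 carbon C3.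
- Comparison: regiocontrol comes from a sacrificial substituent there and from the innate polarity of diene and dienophile here, so the chosen plan is better on that point. Both key steps are little tested on these exact substrates and are equal in mechanistic risk. The chosen plan is likely shorter.

Alternative 3: The cut is O1–C8a. The hydroxymethylene ketone A6 already carries the prenyl ether. With CuI, K3PO4 and a diamine ligand its enolate oxygen couples with the ortho carbon–bromine bond in an intramolecular Ullmann-type etherification that closes ring C and gives A7, the tert-butyldimethylsilyl analogue of 14.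
- In favour: ring A is bought as a bromophenol derivative and O7 is prenylated at the outset. The oxygens are therefore differentiated as cleanly as in the chosen plan (equal), and A7 is one desilylation from the target. Copper-mediated intramolecular O-arylation to chromones is an established reaction type, the route is convergent and it is probably one or two steps shorter. On precedent and step economy this alternative is the better one.
- Against: the ortho-bromo deoxybenzoin behind A6 must be assembled without acid because of the prenyl ether. The hydroxymethylene ketone can lose its formyl group under hot phosphate. The tert-butyldimethylsilyl aryl ether meets base at elevated temperature, and a hot allylic aryl ether risks Claisen rearrangement.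
- Comparison: the chosen plan avoids transition metals and halogenated intermediates and settles the C7 question by polarity. It pays for this with a de novo construction of ring A and a dienophile of limited precedent.

Key step: step 5

Remark on the chemistry: the ring B phenol is carried as a triisopropylsilyl ether and not as a tert-butyldimethylsilyl ether. The less hindered group could be stripped by methoxide from the hot amide acetal (followed by irreversible O-methylation) or passed to the 7-phenoxide under carbonate. The skeletons of 8 and 12 are unchanged.

Remark on the chemistry: the atom mapping of the key step agrees with the target and needs no correction. The diene silyloxy carbon becomes C7, the diene CH2 becomes C8, pyranone C6 becomes C8a and pyranone C5 becomes C4a.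

Remark on the chemistry: all sulfinyl compounds are racemic at sulfur. This stereocentre is destroyed in step 5 and needs no control.

**Route**

Step 1
Reactants: 1 3-hydroxy-4-methoxyphenylacetic acid
Product: 2 methyl 2-(3-hydroxy-4-methoxyphenyl)acetate
Conditions: MeOH, H2SO4 (cat.), reflux
Reagents that add atoms: methanol, CO
Why: Fischer esterification; the acid becomes an acylating agent for step 3 and the phenol is untouched under acid catalysis.

Step 2
Reactants: 2 methyl 2-(3-hydroxy-4-methoxyphenyl)acetate
Product: 3 methyl 2-[4-methoxy-3-(triisopropylsilyloxy)phenyl]acetate
Conditions: iPr3SiCl, imidazole, DMF, rt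
Reagents that add atoms: triisopropylsilyl chloride, CC(C)[Si](Cl)(C(C)C)C(C)C
Why: Imidazole-promoted O-silylation of a phenol; the hindered aryl silyl ether should withstand strong base, amide acetal, dilute acid and carbonate and is removed only by fluoride.

Step 3
Reactants: 3 methyl 2-[4-methoxy-3-(triisopropylsilyloxy)phenyl]acetate; 4 methyl phenyl sulfoxide (racemic)
Product: 6 1-[4-methoxy-3-(triisopropylsilyloxy)phenyl]-3-(phenylsulfinyl)propan-2-one (racemic at sulfur), via (phenylsulfinyl)methyllithium 5 (not isolated)
Conditions: 4 (2.2 equiv), LiN(iPr)2 (2.1 equiv), THF, −78 °C; then 3 added slowly, −78 → −20 °C; aq. NH4Cl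
Reagents that add atoms: none
Why: Claisen-type acylation of an α-sulfinyl carbanion by an ester, the standard entry to β-keto sulfoxides; the second equivalent of 5 deprotonates the product, which prevents over-addition, and slow addition of 3 to cold excess 5 is meant to favour carbonyl attack over enolisation.

Step 4
Reactants: 6 1-[4-methoxy-3-(triisopropylsilyloxy)phenyl]-3-(phenylsulfinyl)propan-2-one
Product: 8 3-[4-methoxy-3-(triisopropylsilyloxy)phenyl]-5-(phenylsulfinyl)-4H-pyran-4-one (racemic at sulfur), via bis(dimethylaminomethylene) ketone 7 (not isolated)
Conditions: Me2NCH(OMe)2 (6 equiv), toluene, 100 °C; evaporate; then 1 M aq. H2SO4, THF, rt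
Reagents that add atoms: N,N-dimethylformamide dimethyl acetal, COC(OC)N(C)C; water, O
Why: Double aminomethylenation of a ketone with two activated methylenes, then acid hydrolysis of one enaminone to the enol, which adds to the other with loss of dimethylamine; this is the known route from 1,3-disubstituted acetones to 3,5-disubstituted 4-pyranones. The sulfoxide has no β-hydrogen on sp3 carbon, so it cannot undergo thermal elimination, and a non-nucleophilic acid avoids Pummerer-type chemistry.

Step 5
Reactants: 8 3-[4-methoxy-3-(triisopropylsilyloxy)phenyl]-5-(phenylsulfinyl)-4H-pyran-4-one; 9 (E)-1-methoxy-3-(trimethylsilyloxy)buta-1,3-diene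
Product: 12 7-hydroxy-3-[4-methoxy-3-(triisopropylsilyloxy)phenyl]-4H-chromen-4-one, via cis-fused sulfinyl cycloadduct 10 (not isolated), via 5-methoxy-5,8-dihydrochromone silyl enol ether 11 (not isolated)
Conditions: 9 (3 equiv), toluene, 80 → 110 °C; then 1 M aq. HCl, THF, rt
Reagents that add atoms: none
Why: The C5=C6 bond of 8 is flanked by the C4 carbonyl and the sulfinyl group and is the only doubly activated alkene, so it should be the dienophile in a normal-demand Diels–Alder reaction with electron-rich 9, while the aryl-bearing C2=C3 bond, a plain vinylogous ester, stays out. The cycloaddition is concerted but asynchronous: the CH2 terminus of 9 bonds first to pyranone C6 (β to the carbonyl, future C8a) and the methoxy-bearing terminus then bonds to the sulfinyl carbon (future C4a), closing ring A suprafacially as a six-membered carbocycle with a cis ring fusion in 10. The closest known reaction type is the cycloaddition of 1-methoxy-3-silyloxybutadienes to sulfinyl-activated enones and quinones and to 3-acylchromones, followed by elimination to a phenol. In 10 the sulfinyl group and H-8a are cis, so thermal syn-elimination of benzenesulfenic acid restores C4a=C8a and gives 11. Dilute acid then hydrolyses the trimethylsilyl enol ether to the C7 ketone, methanol is lost from C5 by β-elimination and the dienone tautomerises to phenol 12. The placement of oxygen at C7 and not C6 follows from polarity matching, since carbonyl and sulfinyl both make C6 the electrophilic carbon and the silyloxy group makes the CH2 terminus of 9 the nucleophilic one. The stereocentres of 10 (C4a, C5, C8a and sulfur) are all destroyed, so endo/exo and facial selectivity are irrelevant. The aryl triisopropylsilyl ether should withstand the dilute acid that cleaves the silyl enol ether, so 12 emerges with one free hydroxyl.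

Step 6
Reactants: 12 7-hydroxy-3-[4-methoxy-3-(triisopropylsilyloxy)phenyl]-4H-chromen-4-one; 13 prenyl bromide (1-bromo-3-methylbut-2-ene)
Product: 14 3-[4-methoxy-3-(triisopropylsilyloxy)phenyl]-7-(3-methylbut-2-enyloxy)-4H-chromen-4-one
Conditions: K2CO3, acetone, 50 °C
Reagents that add atoms: none
Why: Williamson ether synthesis on the only free phenol; the 7-hydroxyl is a vinylogous carboxylic acid and is fully ionised by carbonate, and its soft phenoxide should attack the primary carbon of the allylic bromide by direct SN2 displacement.

Step 7
Reactants: 14 3-[4-methoxy-3-(triisopropylsilyloxy)phenyl]-7-(3-methylbut-2-enyloxy)-4H-chromen-4-one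
Product: 15 7-prenyloxy-3'-hydroxy-4'-methoxyisoflavone, i.e. 3-(3-hydroxy-4-methoxyphenyl)-7-(3-methylbut-2-enyloxy)-4H-chromen-4-one
Conditions: Bu4NF, AcOH, THF, 0 °C
Reagents that add atoms: none
Why: Fluoride-induced cleavage of an aryl silyl ether; buffering with acetic acid keeps the medium from becoming basic enough to open the pyranone at C2, and the prenyl ether is inert to fluoride.

**Compound list**

1 | 3-hydroxy-4-methoxyphenylacetic acid | COc1ccc(CC(=O)O)cc1O | starting material
2 | methyl 2-(3-hydroxy-4-methoxyphenyl)acetate | COC(=O)Cc1ccc(OC)c(O)c1 | intermediate
3 | methyl 2-[4-methoxy-3-(triisopropylsilyloxy)phenyl]acetate | COC(=O)Cc1ccc(OC)c(O[Si](C(C)C)(C(C)C)C(C)C)c1 | intermediate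
4 | methyl phenyl sulfoxide (racemic) | CS(=O)c1ccccc1 | starting material
5 | (phenylsulfinyl)methyllithium (racemic; not isolated) | [Li]CS(=O)c1ccccc1 | intermediate
6 | 1-[4-methoxy-3-(triisopropylsilyloxy)phenyl]-3-(phenylsulfinyl)propan-2-one (racemic at sulfur) | COc1ccc(CC(=O)CS(=O)c2ccccc2)cc1O[Si](C(C)C)(C(C)C)C(C)C | intermediate
7 | 1,5-bis(dimethylamino)-2-[4-methoxy-3-(triisopropylsilyloxy)phenyl]-4-(phenylsulfinyl)penta-1,4-dien-3-one (racemic at sulfur; mixture of double-bond isomers; not isolated) | COc1ccc(C(=CN(C)C)C(=O)C(=CN(C)C)S(=O)c2ccccc2)cc1O[Si](C(C)C)(C(C)C)C(C)C | intermediate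
8 | 3-[4-methoxy-3-(triisopropylsilyloxy)phenyl]-5-(phenylsulfinyl)-4H-pyran-4-one (racemic at sulfur) | COc1ccc(-c2cocc(S(=O)c3ccccc3)c2=O)cc1O[Si](C(C)C)(C(C)C)C(C)C | intermediate
9 | (E)-1-methoxy-3-(trimethylsilyloxy)buta-1,3-diene | CO/C=C/C(=C)O[Si](C)(C)C | starting material
10 | 5-methoxy-3-[4-methoxy-3-(triisopropylsilyloxy)phenyl]-4a-(phenylsulfinyl)-7-(trimethylsilyloxy)-4a,5,8,8a-tetrahydro-4H-chromen-4-one (racemic; sulfinyl group and H-8a cis; epimer mixture at C5 and sulfur; not isolated) | COc1ccc(C2=CO[C@H]3CC(O[Si](C)(C)C)=CC(OC)[C@@]3(S(=O)c4ccccc4)C2=O)cc1O[Si](C(C)C)(C(C)C)C(C)C | intermediate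
11 | 5-methoxy-3-[4-methoxy-3-(triisopropylsilyloxy)phenyl]-7-(trimethylsilyloxy)-5,8-dihydro-4H-chromen-4-one (racemic; not isolated) | COc1ccc(C2=COC3=C(C2=O)C(OC)C=C(O[Si](C)(C)C)C3)cc1O[Si](C(C)C)(C(C)C)C(C)C | intermediate
12 | 7-hydroxy-3-[4-methoxy-3-(triisopropylsilyloxy)phenyl]-4H-chromen-4-one | COc1ccc(-c2coc3cc(O)ccc3c2=O)cc1O[Si](C(C)C)(C(C)C)C(C)C | intermediate
13 | prenyl bromide (1-bromo-3-methylbut-2-ene) | CC(C)=CCBr | starting material
14 | 3-[4-methoxy-3-(triisopropylsilyloxy)phenyl]-7-(3-methylbut-2-enyloxy)-4H-chromen-4-one | COc1ccc(-c2coc3cc(OCC=C(C)C)ccc3c2=O)cc1O[Si](C(C)C)(C(C)C)C(C)C | intermediate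
15 | 7-prenyloxy-3'-hydroxy-4'-methoxyisoflavone | COc1ccc(-c2coc3cc(OCC=C(C)C)ccc3c2=O)cc1O | target

**Step count and risks**

Total step count: 7. Longest linear sequence: 7 steps (1 → 2 → 3 → 6 → 8 → 12 → 14 → 15); 4, 9 and 13 are bought.

Step 5 (key step). The ring oxygen donates into the dienophile double bond, so the cycloaddition may be sluggish, and the sulfenic acid released may destroy the acid-sensitive diene faster than it is consumed. A stepwise conjugate addition followed by opening of the pyranone ring may also compete with ring closure. The fallback gives up the construction of ring A and sets out from 1. Friedel–Crafts acylation of resorcinol with 1 in BF3·OEt2 at 85 °C should give the deoxybenzoin 1-(2,4-dihydroxyphenyl)-2-(3-hydroxy-4-methoxyphenyl)ethan-1-one F1. One-carbon ring closure with DMF, BF3·OEt2 and MeSO2Cl should give 7-hydroxy-3-(3-hydroxy-4-methoxyphenyl)-4H-chromen-4-one F2. Alkylation of F2 with one equivalent of 13 and K2CO3 in acetone, which relies on the higher acidity of the 7-hydroxyl, comes back to the route at 15.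

Step 3. Proton transfer from the acidic benzylic methylene of 3 to the strongly basic carbanion 5 may outrun carbonyl addition, so that the ester is merely enolised and returned on work-up. The fallback sets out from 3 and uses a far less basic one-carbon nucleophile. Dimethylsulfoxonium methylide (Me3S(O)I, KOtBu, THF, reflux) is acylated by 3 to the keto sulfoxonium ylide 1-[dimethyl(oxo)-λ6-sulfanylidene]-3-[4-methoxy-3-(triisopropylsilyloxy)phenyl]propan-2-one F3. Thiophenol in warm MeCN protonates the ylide carbon and its thiolate displaces dimethyl sulfoxide, giving the keto sulfide 1-[4-methoxy-3-(triisopropylsilyloxy)phenyl]-3-(phenylthio)propan-2-one F4. Oxidation at sulfur with NaIO4 in MeOH/H2O at 0 °C comes back to the route at 6.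

Step 4. After the first condensation the ketone is a vinylogous amide, so the second aminomethylenation at the benzylic methylene may stall, and prolonged heating may erode the sulfinyl or silyl group. The fallback sets out from 6 and introduces the second carbon by enolate chemistry. The amide acetal at room temperature should give the mono-enaminone 4-(dimethylamino)-1-[4-methoxy-3-(triisopropylsilyloxy)phenyl]-3-(phenylsulfinyl)but-3-en-2-one F5. Claisen formylation of its benzylic position (LiN(SiMe3)2, THF, −78 °C, then HCO2Et) should give the hydroxymethylene enaminone 1-(dimethylamino)-5-hydroxy-4-[4-methoxy-3-(triisopropylsilyloxy)phenyl]-2-(phenylsulfinyl)penta-1,4-dien-3-one F6. Acidification closes F6 with loss of dimethylamine and comes back to the route at 8.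

Step 6. Under carbonate the silyl group may transfer from O3' to the 7-phenoxide and blur the distinction between the two oxygens, and C-alkylation at C8 or SN2' attack on the allylic bromide may compete. The fallback sets out from 12 and avoids a free phenoxide altogether. Mitsunobu etherification with 3-methylbut-2-en-1-ol, PPh3 and diisopropyl azodicarboxylate in THF at 0 °C comes back to the route at 14. It makes no compound outside the list (F0).

**Further compounds**

F1 | step 5 | 1-(2,4-dihydroxyphenyl)-2-(3-hydroxy-4-methoxyphenyl)ethan-1-one | COc1ccc(CC(=O)c2ccc(O)cc2O)cc1O
F2 | step 5 | 7-hydroxy-3-(3-hydroxy-4-methoxyphenyl)-4H-chromen-4-one | COc1ccc(-c2coc3cc(O)ccc3c2=O)cc1O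
F3 | step 3 | 1-[dimethyl(oxo)-λ6-sulfanylidene]-3-[4-methoxy-3-(triisopropylsilyloxy)phenyl]propan-2-one | COc1ccc(CC(=O)C=S(C)(C)=O)cc1O[Si](C(C)C)(C(C)C)C(C)C
F4 | step 3 | 1-[4-methoxy-3-(triisopropylsilyloxy)phenyl]-3-(phenylthio)propan-2-one | COc1ccc(CC(=O)CSc2ccccc2)cc1O[Si](C(C)C)(C(C)C)C(C)C
F5 | step 4 | 4-(dimethylamino)-1-[4-methoxy-3-(triisopropylsilyloxy)phenyl]-3-(phenylsulfinyl)but-3-en-2-one (racemic at sulfur) | COc1ccc(CC(=O)C(=CN(C)C)S(=O)c2ccccc2)cc1O[Si](C(C)C)(C(C)C)C(C)C
F6 | step 4 | 1-(dimethylamino)-5-hydroxy-4-[4-methoxy-3-(triisopropylsilyloxy)phenyl]-2-(phenylsulfinyl)penta-1,4-dien-3-one (racemic at sulfur; enol and double-bond isomers) | COc1ccc(C(=CO)C(=O)C(=CN(C)C)S(=O)c2ccccc2)cc1O[Si](C(C)C)(C(C)C)C(C)C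
F0 | step 6 | none | none
A1 | alternative 1 | (Z)-3-[3-(benzyloxy)phenoxy]-2-[3-(benzyloxy)-4-methoxyphenyl]acrylic acid | OC(=O)/C(=C\Oc1cccc(OCc2ccccc2)c1)c1ccc(OC)c(OCc2ccccc2)c1
A2 | alternative 1 | 7-(benzyloxy)-3-[3-(benzyloxy)-4-methoxyphenyl]-4H-chromen-4-one | COc1ccc(-c2coc3cc(OCc4ccccc4)ccc3c2=O)cc1OCc1ccccc1
A3 | alternative 2 | 5-(benzyloxy)-3-chloro-2-(trimethylsilyl)phenyl trifluoromethanesulfonate | C[Si](C)(C)c1c(Cl)cc(OCc2ccccc2)cc1OS(=O)(=O)C(F)(F)F
A4 | alternative 2 | 2-[3-(benzyloxy)-4-methoxyphenyl]-3,3-dimethoxypropanoic acid (racemic) | COC(OC)C(C(=O)O)c1ccc(OC)c(OCc2ccccc2)c1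
A5 | alternative 2 | 1-[4-(benzyloxy)-2-chloro-6-hydroxyphenyl]-2-[3-(benzyloxy)-4-methoxyphenyl]-3,3-dimethoxypropan-1-one (racemic) | COC(OC)C(C(=O)c1c(O)cc(OCc2ccccc2)cc1Cl)c1ccc(OC)c(OCc2ccccc2)c1
A6 | alternative 3 | 1-[2-bromo-4-(3-methylbut-2-enyloxy)phenyl]-2-[3-(tert-butyldimethylsilyloxy)-4-methoxyphenyl]-3-hydroxyprop-2-en-1-one (enol and double-bond isomers) | COc1ccc(C(=CO)C(=O)c2ccc(OCC=C(C)C)cc2Br)cc1O[Si](C)(C)C(C)(C)C
A7 | alternative 3 | 3-[3-(tert-butyldimethylsilyloxy)-4-methoxyphenyl]-7-(3-methylbut-2-enyloxy)-4H-chromen-4-one | COc1ccc(-c2coc3cc(OCC=C(C)C)ccc3c2=O)cc1O[Si](C)(C)C(C)(C)C
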